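**Plan**

1. Numbering: the carbocycle runs from C1 (methyl-bearing alkene carbon) to C14 through C5 (carries formyl carbon C17), C9 (carries the CH2O carbon C16) and the oxolane CH carbons C10 and C12; C11 is the oxolane CH2 and C15 the CMe2 carbon.
2. Retrosynthetic cuts, in order: malonate ester C–O; C5=C6 (opens the 14-membered ring); C4–C5; O–C10 together with C9–C16; C9=C10; C14–C1; C13=C14; last the O–C15 bond of a lactone.
3. Enabling feature: the ring O–C15Me2–C12H–C11H2–C10 holds the atoms of a 2,2-dimethylcyclopropanecarboxylic acid whose CH–CMe2 bond is broken and whose carboxyl oxygen sits on the CMe2 carbon. It is therefore taken as terebic acid (C10 = lactone carbonyl, C13 = free carboxyl) and made from trans-caronic acid.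
4. Forward order: lactone ring first (step 2); chain C13–C4 by B-alkyl Suzuki coupling; chain C9–C6 by olefination of the lactol; oxolane by oxypalladation–carbonylation; carbocycle last by intramolecular Horner–Wadsworth–Emmons reaction; then malonylation.
5. Stereochemistry: C12 comes from (1R,3R)-trans-chrysanthemic acid; C10 is set cis to C12 in the oxolane closure and C9 by anti addition across an E-alkene; Z C1=C2 comes from a Z-iodoalkene and E C5=C6 from the olefination.

Key step: step 2

Remark: step 2 is assumed to leave the C12–H centre untouched; the optical purity of 4 would be confirmed (and raised by crystallisation if needed) before it is carried on. Compounds 1, 8 and 13 are taken as purchased.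

**Route**

Step 1
Reactants: 1 (1R,3R)-trans-chrysanthemic acid
Product: 3 (1R,3R)-trans-caronic acid (= (1R,2R)-3,3-dimethylcyclopropane-1,2-dicarboxylic acid), via ozonide 2 (not isolated)
Conditions: O3, CH2Cl2, −78 °C; then 30% aq. H2O2, HCO2H, 40 °C
Reagents that add atoms: ozone, O=[O+][O-]; hydrogen peroxide, OO
Why: Ozonolysis with oxidative work-up cleaves only the electron-rich trisubstituted alkene, turning the isobutenyl CH into the second carboxyl group and releasing acetone, while both ring stereocentres stay untouched.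

Step 2
Reactants: 3 (1R,3R)-trans-caronic acid
Product: 4 (R)-terebic acid (= (3R)-2,2-dimethyl-5-oxooxolane-3-carboxylic acid)
Conditions: 48% aq. HBr, 100 °C
Reagents that add atoms: none
Why: Protonation at a ring CH carbon and heterolysis of its bond to CMe2 release the cyclopropane strain and leave a tertiary cation at C15, which the carboxyl on the new CH2 arm (C11) traps through oxygen to close the five-membered lactone (5-exo cation capture; the other carboxyl could only give a four-membered ring). The closest known reaction type is the acid-induced isomerisation of cyclopropanecarboxylic acids to γ-lactones, known for caronic acid itself. No stereocentre is created: the untouched CH becomes C12 with its hydrogen and configuration unchanged. The step needs cleavage of a CH–CMe2 bond and not of the CH–CH bond, and only the former leads to a tertiary cation. The C2 axis of the trans-diacid makes the two CH–CMe2 bonds equivalent, so a single lactone enantiomer is expected. Because the isobutenyl group is already gone no allyl cation can divert the opening, and heating is stopped at full conversion since reversible ionisation of the lactone towards teraconic acid would erode the optical purity.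

Step 3
Reactants: 4 (R)-terebic acid
Product: 5 (4S)-4-(hydroxymethyl)-5,5-dimethyloxolan-2-one
Conditions: BH3·SMe2, THF, 0 °C → rt; aq. work-up
Reagents that add atoms: none
Why: Chemoselective borane reduction: the free carboxylic acid is reduced through its acyloxyborane much faster than the lactone, so only C13 becomes a primary alcohol and C12 is not touched.

Step 4
Reactants: 5 (4S)-4-(hydroxymethyl)-5,5-dimethyloxolan-2-one
Product: 6 (3R)-2,2-dimethyl-5-oxooxolane-3-carbaldehyde
Conditions: Dess–Martin periodinane, CH2Cl2, 0 °C → rt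
Reagents that add atoms: none
Why: Dess–Martin oxidation is neutral and stops at the aldehyde, so the α-stereocentre C12 and the β-acyloxy linkage are never exposed to base; the aldehyde is used at once.

Step 5
Reactants: 6 (3R)-2,2-dimethyl-5-oxooxolane-3-carbaldehyde
Product: 7 (4S)-4-ethenyl-5,5-dimethyloxolan-2-one
Conditions: Zn, CH2Br2, TiCl4, THF/CH2Cl2, 0 °C → rt
Reagents that add atoms: dibromomethane, BrCBr
Why: Takai–Lombardo methylenation: the non-basic zinc–titanium methylene reagent converts the aldehyde into the terminal alkene (adding C14) without enolisation, β-elimination or attack on the lactone, so C12 keeps its configuration.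

Step 6
Reactants: 8 3-[(tert-butyldimethylsilyl)oxy]propanal
Product: 9 (Z)-tert-butyl[(4-iodopent-3-en-1-yl)oxy]dimethylsilane
Conditions: EtPPh3I, n-BuLi, THF, 0 °C; I2, −78 °C; NaN(SiMe3)2, −20 °C; then 8, −78 → −20 °C
Reagents that add atoms: ethyltriphenylphosphonium iodide, CC[P+](c1ccccc1)(c1ccccc1)c1ccccc1.[I-]; iodine, II
Why: Stork–Zhao-type Wittig reaction of the α-iodo ylide Ph3P=C(I)CH3 gives the 2-iodoalk-2-ene with iodine cis to the chain (Z) under kinetic control at low temperature.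

Step 7
Reactants: 7 (4S)-4-ethenyl-5,5-dimethyloxolan-2-one; 9 (Z)-tert-butyl[(4-iodopent-3-en-1-yl)oxy]dimethylsilane
Product: 11 (4R)-4-[(3Z)-6-[(tert-butyldimethylsilyl)oxy]-3-methylhex-3-en-1-yl]-5,5-dimethyloxolan-2-one, via alkylborane 10 (not isolated)
Conditions: 9-BBN, THF, 0 °C → rt; then 9, PdCl2(dppf) (5 mol%), AsPh3, Cs2CO3, DMF/THF/H2O, rt
Reagents that add atoms: none
Why: 9-BBN adds anti-Markovnikov to the vinyl group without touching the lactone, and the B-alkyl Suzuki–Miyaura coupling joins C14 to C1 with retention of the iodoalkene geometry, which fixes the Z C1=C2 bond.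

Step 8
Reactants: 11 (4R)-4-[(3Z)-6-[(tert-butyldimethylsilyl)oxy]-3-methylhex-3-en-1-yl]-5,5-dimethyloxolan-2-one
Product: 12 (4R)-4-[(3Z)-6-[(tert-butyldimethylsilyl)oxy]-3-methylhex-3-en-1-yl]-5,5-dimethyloxolan-2-ol (both anomers)
Conditions: i-Bu2AlH, CH2Cl2, −78 °C; aq. KNaC4H4O6
Reagents that add atoms: none
Why: Half-reduction of a γ-lactone: at −78 °C the hydride adds once and the aluminium hemiacetal survives until work-up, which gives the lactol.

Step 9
Reactants: 13 4-chloro-1,1-dimethoxybutane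
Product: 14 5-[(4,4-dimethoxybutyl)sulfanyl]-1-phenyl-1H-tetrazole
Conditions: 1-phenyl-1H-tetrazole-5-thiol, K2CO3, NaI (cat.), DMF, 60 °C
Reagents that add atoms: 1-phenyl-1H-tetrazole-5-thiol, Sc1nnnn1-c1ccccc1
Why: SN2 displacement of the primary chloride by the thiolate under iodide catalysis gives the sulfide for the Julia–Kocienski reagent.

Step 10
Reactants: 14 5-[(4,4-dimethoxybutyl)sulfanyl]-1-phenyl-1H-tetrazole
Product: 15 5-[(4,4-dimethoxybutyl)sulfonyl]-1-phenyl-1H-tetrazole
Conditions: mCPBA, NaHCO3, CH2Cl2, 0 °C → rt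
Reagents that add atoms: 3-chloroperoxybenzoic acid, OOC(=O)c1cccc(Cl)c1
Why: Peracid oxidation takes the sulfide through the sulfoxide to the sulfone, and the hydrogencarbonate buffer keeps the dimethyl acetal intact.

Step 11
Reactants: 12 (4R)-4-[(3Z)-6-[(tert-butyldimethylsilyl)oxy]-3-methylhex-3-en-1-yl]-5,5-dimethyloxolan-2-ol; 15 5-[(4,4-dimethoxybutyl)sulfonyl]-1-phenyl-1H-tetrazole
Product: 16 (3R,6Z)-9-[(tert-butyldimethylsilyl)oxy]-3-[(2E)-6,6-dimethoxyhex-2-en-1-yl]-2,6-dimethylnon-6-en-2-ol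
Conditions: KN(SiMe3)2 (2.5 equiv), DME, −60 °C → rt
Reagents that add atoms: none
Why: Julia–Kocienski olefination: the lactolate equilibrates with the open hydroxy-aldehyde, the metallated phenyltetrazolyl sulfone adds to C10, and Smiles rearrangement with loss of SO2 and tetrazolate gives the C9=C10 alkene, E by the known preference of this sulfone with a potassium base in DME, while the tertiary C15 alcohol is freed.

Step 12
Reactants: 16 (3R,6Z)-9-[(tert-butyldimethylsilyl)oxy]-3-[(2E)-6,6-dimethoxyhex-2-en-1-yl]-2,6-dimethylnon-6-en-2-ol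
Product: 17 methyl (2S)-2-[(2R,4R)-4-[(3Z)-6-[(tert-butyldimethylsilyl)oxy]-3-methylhex-3-en-1-yl]-5,5-dimethyloxolan-2-yl]-5,5-dimethoxypentanoate
Conditions: PdCl2 (10 mol%), CuCl2 (3 equiv), NaOAc (3 equiv), CO (1 atm), MeOH, rt
Reagents that add atoms: carbon monoxide, [C-]#[O+]; methanol, CO
Why: Semmelhack intramolecular alkoxycarbonylation: divalent palladium activates the disubstituted alkene, the tertiary alcohol attacks C10 in 5-exo fashion anti to the metal through an envelope with the C12 chain and the alkene both pseudo-equatorial (C10 cis to C12, an axial alkene would clash with the syn methyl on C15), and CO insertion with retention followed by methanolysis places C16 on C9 anti to the new C–O bond, which from the E-alkene gives the required C9/C10 relationship; the acetate buffer protects the silyl ether and the trisubstituted alkene.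

Step 13
Reactants: 17 methyl (2S)-2-[(2R,4R)-4-[(3Z)-6-[(tert-butyldimethylsilyl)oxy]-3-methylhex-3-en-1-yl]-5,5-dimethyloxolan-2-yl]-5,5-dimethoxypentanoate
Product: 18 methyl (2S)-2-[(2R,4R)-4-[(3Z)-6-hydroxy-3-methylhex-3-en-1-yl]-5,5-dimethyloxolan-2-yl]-5,5-dimethoxypentanoate
Conditions: CSA (10 mol%), MeOH, 0 °C
Reagents that add atoms: none
Why: Acid-catalysed methanolysis removes the primary silyl ether, while in methanol the dimethyl acetal and the methyl ester can only exchange with themselves.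

Step 14
Reactants: 18 methyl (2S)-2-[(2R,4R)-4-[(3Z)-6-hydroxy-3-methylhex-3-en-1-yl]-5,5-dimethyloxolan-2-yl]-5,5-dimethoxypentanoate
Product: 19 methyl (2S)-2-[(2R,4R)-4-[(3Z)-6-iodo-3-methylhex-3-en-1-yl]-5,5-dimethyloxolan-2-yl]-5,5-dimethoxypentanoate
Conditions: I2, PPh3, imidazole, CH2Cl2, 0 °C → rt
Reagents that add atoms: iodine, II
Why: Appel-type iodination: the primary alcohol is activated as its oxyphosphonium ion and displaced by iodide (SN2) under imidazole buffering that spares the acetal.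

Step 15
Reactants: 19 methyl (2S)-2-[(2R,4R)-4-[(3Z)-6-iodo-3-methylhex-3-en-1-yl]-5,5-dimethyloxolan-2-yl]-5,5-dimethoxypentanoate
Product: 20 methyl (2S)-2-[(2R,4R)-4-[(3Z)-7-(diethoxyphosphoryl)-8-ethoxy-3-methyl-8-oxooct-3-en-1-yl]-5,5-dimethyloxolan-2-yl]-5,5-dimethoxypentanoate (both C5 epimers)
Conditions: (EtO)2P(O)CH2CO2Et (3 equiv), NaH, DMF, 0 → 60 °C
Reagents that add atoms: triethyl phosphonoacetate, CCOC(=O)CP(=O)(OCC)OCC
Why: SN2 alkylation of sodium triethyl phosphonoacetate by the primary iodide forms C4–C5 and brings in C17; the stabilised anion is too weak a base to enolise the C16 ester, and the new centre at C5 disappears in step 17.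

Step 16
Reactants: 20 methyl (2S)-2-[(2R,4R)-4-[(3Z)-7-(diethoxyphosphoryl)-8-ethoxy-3-methyl-8-oxooct-3-en-1-yl]-5,5-dimethyloxolan-2-yl]-5,5-dimethoxypentanoate
Product: 21 methyl (2S)-2-[(2R,4R)-4-[(3Z)-7-(diethoxyphosphoryl)-8-ethoxy-3-methyl-8-oxooct-3-en-1-yl]-5,5-dimethyloxolan-2-yl]-5-oxopentanoate
Conditions: 2 M aq. HCl/THF (1:4), 0 °C → rt
Reagents that add atoms: water, O
Why: Dilute aqueous acid hydrolyses the dimethyl acetal to the C6 aldehyde, and the esters, phosphonate, oxolane and alkene are stable under these conditions.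

Step 17
Reactants: 21 methyl (2S)-2-[(2R,4R)-4-[(3Z)-7-(diethoxyphosphoryl)-8-ethoxy-3-methyl-8-oxooct-3-en-1-yl]-5,5-dimethyloxolan-2-yl]-5-oxopentanoate
Product: 22 ethyl (1R,4Z,8E,12S,13R)-12-(methoxycarbonyl)-4,15,15-trimethyl-14-oxabicyclo[11.2.1]hexadeca-4,8-diene-8-carboxylate
Conditions: LiCl, DBU, MeCN, slow addition, 1 mM, rt
Reagents that add atoms: none
Why: Intramolecular Horner–Wadsworth–Emmons reaction under Masamune–Roush conditions at high dilution closes the 14-membered ring at C5=C6; reversible addition funnels to the E-enoate (ester trans to C7), and the mild amine base does not enolise the C16 ester.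

Step 18
Reactants: 22 ethyl (1R,4Z,8E,12S,13R)-12-(methoxycarbonyl)-4,15,15-trimethyl-14-oxabicyclo[11.2.1]hexadeca-4,8-diene-8-carboxylate
Product: 23 [(1R,4Z,8E,12R,13R)-12-(hydroxymethyl)-4,15,15-trimethyl-14-oxabicyclo[11.2.1]hexadeca-4,8-dien-8-yl]methanol
Conditions: i-Bu2AlH (6 equiv), CH2Cl2, −78 → 0 °C; aq. KNaC4H4O6
Reagents that add atoms: none
Why: i-Bu2AlH reduces the saturated methyl ester and, by 1,2-addition, the conjugated ethyl ester to the two primary alcohols without touching the alkenes or the stereocentres.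

Step 19
Reactants: 23 [(1R,4Z,8E,12R,13R)-12-(hydroxymethyl)-4,15,15-trimethyl-14-oxabicyclo[11.2.1]hexadeca-4,8-dien-8-yl]methanol
Product: 24 (1R,4Z,8E,12R,13R)-12-(hydroxymethyl)-4,15,15-trimethyl-14-oxabicyclo[11.2.1]hexadeca-4,8-diene-8-carbaldehyde
Conditions: MnO2, CH2Cl2, rt
Reagents that add atoms: none
Why: MnO2 oxidises only the allylic alcohol, so the enal forms with the E geometry retained and the saturated C16 alcohol stays free.

Step 20
Reactants: 24 (1R,4Z,8E,12R,13R)-12-(hydroxymethyl)-4,15,15-trimethyl-14-oxabicyclo[11.2.1]hexadeca-4,8-diene-8-carbaldehyde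
Product: 25 3-{[(1R,4Z,8E,12R,13R)-8-formyl-4,15,15-trimethyl-14-oxabicyclo[11.2.1]hexadeca-4,8-dien-12-yl]methoxy}-3-oxopropanoic acid (CNP0170412.1)
Conditions: Meldrum's acid, toluene, 90 °C
Reagents that add atoms: Meldrum's acid, CC1(C)OC(=O)CC(=O)O1
Why: Thermal alcoholysis of Meldrum's acid: the primary alcohol opens the dioxanedione and acetone is lost, giving the malonic half-ester directly without a protecting group, and without amine base the hindered enal is not expected to undergo Knoevenagel condensation.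

**Compound list**

1 | (1R,3R)-trans-chrysanthemic acid | O=C(O)[C@@H]1[C@@H](C=C(C)C)C1(C)C | starting material
2 | (1R,3R)-3-(5,5-dimethyl-1,2,4-trioxolan-3-yl)-2,2-dimethylcyclopropane-1-carboxylic acid (ozonide, both epimers at the trioxolane carbon) | O=C(O)[C@@H]1[C@@H](C2OOC(C)(C)O2)C1(C)C | intermediate
3 | (1R,3R)-trans-caronic acid, (1R,2R)-3,3-dimethylcyclopropane-1,2-dicarboxylic acid | O=C(O)[C@@H]1[C@@H](C(=O)O)C1(C)C | intermediate
4 | (R)-terebic acid, (3R)-2,2-dimethyl-5-oxooxolane-3-carboxylic acid | O=C1C[C@@H](C(=O)O)C(C)(C)O1 | intermediate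
5 | (4S)-4-(hydroxymethyl)-5,5-dimethyloxolan-2-one | O=C1C[C@@H](CO)C(C)(C)O1 | intermediate
6 | (3R)-2,2-dimethyl-5-oxooxolane-3-carbaldehyde | O=C1C[C@@H](C=O)C(C)(C)O1 | intermediate
7 | (4S)-4-ethenyl-5,5-dimethyloxolan-2-one | O=C1C[C@@H](C=C)C(C)(C)O1 | intermediate
8 | 3-[(tert-butyldimethylsilyl)oxy]propanal | O=CCCO[Si](C)(C)C(C)(C)C | starting material
9 | (Z)-tert-butyl[(4-iodopent-3-en-1-yl)oxy]dimethylsilane | C/C(I)=C/CCO[Si](C)(C)C(C)(C)C | intermediate
10 | (4R)-4-[2-(9-borabicyclo[3.3.1]nonan-9-yl)ethyl]-5,5-dimethyloxolan-2-one | O=C1C[C@@H](CCB2C3CCCC2CCC3)C(C)(C)O1 | intermediate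
11 | (4R)-4-[(3Z)-6-[(tert-butyldimethylsilyl)oxy]-3-methylhex-3-en-1-yl]-5,5-dimethyloxolan-2-one | O=C1C[C@@H](CC/C(C)=C\CCO[Si](C)(C)C(C)(C)C)C(C)(C)O1 | intermediate
12 | (4R)-4-[(3Z)-6-[(tert-butyldimethylsilyl)oxy]-3-methylhex-3-en-1-yl]-5,5-dimethyloxolan-2-ol (both anomers) | OC1C[C@@H](CC/C(C)=C\CCO[Si](C)(C)C(C)(C)C)C(C)(C)O1 | intermediate
13 | 4-chloro-1,1-dimethoxybutane | COC(CCCCl)OC | starting material
14 | 5-[(4,4-dimethoxybutyl)sulfanyl]-1-phenyl-1H-tetrazole | COC(CCCSc1nnnn1-c1ccccc1)OC | intermediate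
15 | 5-[(4,4-dimethoxybutyl)sulfonyl]-1-phenyl-1H-tetrazole | COC(CCCS(=O)(=O)c1nnnn1-c1ccccc1)OC | intermediate
16 | (3R,6Z)-9-[(tert-butyldimethylsilyl)oxy]-3-[(2E)-6,6-dimethoxyhex-2-en-1-yl]-2,6-dimethylnon-6-en-2-ol | COC(CC/C=C/C[C@@H](CC/C(C)=C\CCO[Si](C)(C)C(C)(C)C)C(C)(C)O)OC | intermediate
17 | methyl (2S)-2-[(2R,4R)-4-[(3Z)-6-[(tert-butyldimethylsilyl)oxy]-3-methylhex-3-en-1-yl]-5,5-dimethyloxolan-2-yl]-5,5-dimethoxypentanoate | COC(=O)[C@@H](CCC(OC)OC)[C@H]1C[C@@H](CC/C(C)=C\CCO[Si](C)(C)C(C)(C)C)C(C)(C)O1 | intermediate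
18 | methyl (2S)-2-[(2R,4R)-4-[(3Z)-6-hydroxy-3-methylhex-3-en-1-yl]-5,5-dimethyloxolan-2-yl]-5,5-dimethoxypentanoate | COC(=O)[C@@H](CCC(OC)OC)[C@H]1C[C@@H](CC/C(C)=C\CCO)C(C)(C)O1 | intermediate
19 | methyl (2S)-2-[(2R,4R)-4-[(3Z)-6-iodo-3-methylhex-3-en-1-yl]-5,5-dimethyloxolan-2-yl]-5,5-dimethoxypentanoate | COC(=O)[C@@H](CCC(OC)OC)[C@H]1C[C@@H](CC/C(C)=C\CCI)C(C)(C)O1 | intermediate
20 | methyl (2S)-2-[(2R,4R)-4-[(3Z)-7-(diethoxyphosphoryl)-8-ethoxy-3-methyl-8-oxooct-3-en-1-yl]-5,5-dimethyloxolan-2-yl]-5,5-dimethoxypentanoate (both C5 epimers) | COC(=O)[C@@H](CCC(OC)OC)[C@H]1C[C@@H](CC/C(C)=C\CCC(C(=O)OCC)P(=O)(OCC)OCC)C(C)(C)O1 | intermediate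
21 | methyl (2S)-2-[(2R,4R)-4-[(3Z)-7-(diethoxyphosphoryl)-8-ethoxy-3-methyl-8-oxooct-3-en-1-yl]-5,5-dimethyloxolan-2-yl]-5-oxopentanoate | COC(=O)[C@@H](CCC=O)[C@H]1C[C@@H](CC/C(C)=C\CCC(C(=O)OCC)P(=O)(OCC)OCC)C(C)(C)O1 | intermediate
22 | ethyl (1R,4Z,8E,12S,13R)-12-(methoxycarbonyl)-4,15,15-trimethyl-14-oxabicyclo[11.2.1]hexadeca-4,8-diene-8-carboxylate | C/C1=C/CC/C(C(=O)OCC)=C\CC[C@H](C(=O)OC)[C@H]2C[C@@H](CC1)C(C)(C)O2 | intermediate
23 | [(1R,4Z,8E,12R,13R)-12-(hydroxymethyl)-4,15,15-trimethyl-14-oxabicyclo[11.2.1]hexadeca-4,8-dien-8-yl]methanol | C/C1=C/CC/C(CO)=C\CC[C@H](CO)[C@H]2C[C@@H](CC1)C(C)(C)O2 | intermediate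
24 | (1R,4Z,8E,12R,13R)-12-(hydroxymethyl)-4,15,15-trimethyl-14-oxabicyclo[11.2.1]hexadeca-4,8-diene-8-carbaldehyde | C/C1=C/CC/C(C=O)=C\CC[C@H](CO)[C@H]2C[C@@H](CC1)C(C)(C)O2 | intermediate
25 | 3-{[(1R,4Z,8E,12R,13R)-8-formyl-4,15,15-trimethyl-14-oxabicyclo[11.2.1]hexadeca-4,8-dien-12-yl]methoxy}-3-oxopropanoic acid | C/C1=C/CC/C(C=O)=C\CC[C@H](COC(=O)CC(=O)O)[C@H]2C[C@@H](CC1)C(C)(C)O2 | target

**Step count**

Total: 20 steps. Longest linear sequence: 17 steps (steps 1–5, 7, 8, 11–20).

**Steps most likely to fail**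

Step 12. The oxypalladation may discriminate poorly between the two alkene faces, so that C10 forms on both sides relative to C12, or the secondary alkylpalladium may lose a β-hydrogen before CO inserts. The fallback closes the carbocycle first and the oxolane last, so that the ring enforces the cis junction. It sets out from 16. Acid methanolysis (CSA, MeOH) should give the primary–tertiary diol F1. PPh3/I2/imidazole converts only the primary alcohol and gives the primary iodide F2. Alkylation of sodium triethyl phosphonoacetate gives the phosphonoacetate F3, and dilute aqueous acid frees the hydroxy aldehyde F4. Masamune–Roush ring closure (LiCl, DBU, MeCN, high dilution) gives the macrocyclic hydroxy triene ester F5. PdCl2/CuCl2/NaOAc/CO/MeOH then closes the oxolane across C10 and C12, which inside the 14-membered ring can only bridge cis, while anti addition to the in-ring E-alkene still sets C9. The fallback comes back to the route at 22.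

Step 17. Intermolecular olefination may outrun ring closure and give oligomers, or strain in the cyclic transition state may erode the E preference. The fallback forms the same bond by ring-closing metathesis and sets out from 20. Horner–Wadsworth–Emmons reaction with formaldehyde (aq. HCHO, K2CO3) gives the 2-substituted acrylate F6. Dilute aqueous acid gives the acrylate aldehyde F7, and Takai–Lombardo methylenation (Zn, CH2Br2, TiCl4) gives the terminal alkene F8. Second-generation Grubbs catalyst in toluene at 80 °C and high dilution should close C5=C6 with loss of ethene, the trisubstituted C1=C2 alkene being too hindered to compete. The fallback comes back to the route at 22.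

Step 11. The lactolate may open to the hydroxy-aldehyde too slowly for the short-lived metallated sulfone, or the neighbouring alkoxide may erode the E selectivity. The fallback builds the E-alkene by hydrometalation and cross-coupling and sets out from 12. Ohira–Bestmann homologation (dimethyl (1-diazo-2-oxopropyl)phosphonate, K2CO3, MeOH) gives the terminal alkyne F9. Hydrozirconation with Cp2Zr(H)Cl (excess, the alcohol consumes one equivalent) followed by I2 gives the E-iodoalkene F10. B-alkyl Suzuki coupling (PdCl2(dppf), AsPh3, Cs2CO3, DMF/THF/H2O) with the dimethoxypropylborane F11, made from 3,3-dimethoxyprop-1-ene and 9-BBN, joins C8 to C9 with retention. The fallback comes back to the route at 16.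

**Further compounds**

F1 | step 12 | (3R,6Z)-3-[(2E)-6,6-dimethoxyhex-2-en-1-yl]-2,6-dimethylnon-6-ene-2,9-diol | COC(CC/C=C/C[C@@H](CC/C(C)=C\CCO)C(C)(C)O)OC
F2 | step 12 | (3R,6Z)-3-[(2E)-6,6-dimethoxyhex-2-en-1-yl]-9-iodo-2,6-dimethylnon-6-en-2-ol | COC(CC/C=C/C[C@@H](CC/C(C)=C\CCI)C(C)(C)O)OC
F3 | step 12 | ethyl (5Z,9R,11E)-2-(diethoxyphosphoryl)-9-(2-hydroxypropan-2-yl)-15,15-dimethoxy-6-methylpentadeca-5,11-dienoate (both C2 epimers) | COC(CC/C=C/C[C@@H](CC/C(C)=C\CCC(C(=O)OCC)P(=O)(OCC)OCC)C(C)(C)O)OC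
F4 | step 12 | ethyl (5Z,9R,11E)-2-(diethoxyphosphoryl)-9-(2-hydroxypropan-2-yl)-6-methyl-15-oxopentadeca-5,11-dienoate | O=CCC/C=C/C[C@@H](CC/C(C)=C\CCC(C(=O)OCC)P(=O)(OCC)OCC)C(C)(C)O
F5 | step 12 | ethyl (1E,5E,8R,11Z)-8-(2-hydroxypropan-2-yl)-11-methylcyclotetradeca-1,5,11-triene-1-carboxylate | C/C1=C/CC/C(C(=O)OCC)=C\CC/C=C/C[C@@H](CC1)C(C)(C)O
F6 | step 17 | methyl (2S)-2-[(2R,4R)-4-[(3Z)-7-(ethoxycarbonyl)-3-methylocta-3,7-dien-1-yl]-5,5-dimethyloxolan-2-yl]-5,5-dimethoxypentanoate | COC(=O)[C@@H](CCC(OC)OC)[C@H]1C[C@@H](CC/C(C)=C\CCC(=C)C(=O)OCC)C(C)(C)O1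
F7 | step 17 | methyl (2S)-2-[(2R,4R)-4-[(3Z)-7-(ethoxycarbonyl)-3-methylocta-3,7-dien-1-yl]-5,5-dimethyloxolan-2-yl]-5-oxopentanoate | COC(=O)[C@@H](CCC=O)[C@H]1C[C@@H](CC/C(C)=C\CCC(=C)C(=O)OCC)C(C)(C)O1
F8 | step 17 | methyl (2S)-2-[(2R,4R)-4-[(3Z)-7-(ethoxycarbonyl)-3-methylocta-3,7-dien-1-yl]-5,5-dimethyloxolan-2-yl]hex-5-enoate | COC(=O)[C@@H](CCC=C)[C@H]1C[C@@H](CC/C(C)=C\CCC(=C)C(=O)OCC)C(C)(C)O1
F9 | step 11 | (3R,6Z)-9-[(tert-butyldimethylsilyl)oxy]-2,6-dimethyl-3-(prop-2-yn-1-yl)non-6-en-2-ol | C#CC[C@@H](CC/C(C)=C\CCO[Si](C)(C)C(C)(C)C)C(C)(C)O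
F10 | step 11 | (3R,6Z)-9-[(tert-butyldimethylsilyl)oxy]-3-[(2E)-3-iodoprop-2-en-1-yl]-2,6-dimethylnon-6-en-2-ol | I/C=C/C[C@@H](CC/C(C)=C\CCO[Si](C)(C)C(C)(C)C)C(C)(C)O
F11 | step 11 | 9-(3,3-dimethoxypropyl)-9-borabicyclo[3.3.1]nonane | COC(CCB1C2CCCC1CCC2)OC
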